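The cyclohexane (ring A, C5–C10) is opened at C5–C6. The feature exploited is the cis pair on ring A of the C6 carbinol and the C5 substituent with its C4=C3 methylidene, read as a 2-borylated homoallylic alcohol. One copper-catalysed borylative allene–aldehyde cyclisation forms C5–C6 and C4–B, closes ring A, sets C5 and C6, and leaves a vinylboronate as the handle for C15. Precursor 22 is a trans-disubstituted γ-lactone (ring B, C7/C8) bearing the C6 aldehyde on C7 and, on C8, the C9 silyl ether and quaternary C10 (methyl, vinyl, allenyl). C8 comes from the chiral pool, C7 from a trans photoaddition, C9/C10 from one allylboration.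

Key step: step 12

Remark: atoms carry elemane numbers (ring A = C5–C10; ring B = C7–C8–O–C12–C11 with C13 on C11; C3=C4–C15 on C5; vinyl C1=C2 and methyl C14 on C10; β = face of the C10 methyl); the target is taken as 5R,6S,7S,8R,9S,10S with a trans-fused lactone. Because a free terminal enyne is prone to 1,5-substitution under metal-catalysed borylation, the Z allylboronate is assumed to be best built with fixed geometry from propyne, and C6 is carried as a dioxolane so that the sensitive aldehyde appears only in step 11.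

Step 1
Reactants: 1 (R)-5-oxotetrahydrofuran-2-carboxylic acid
Product: 2 (R)-5-(hydroxymethyl)dihydrofuran-2(3H)-one
Conditions: BH3·SMe2, THF, 0 °C → rt; MeOH quench
Reagents that add atoms: none
Why: Borane reduces the carboxylic acid far faster than the lactone (chemoselective borane reduction), and the C8 stereocentre is not touched.

Step 2
Reactants: 2 (R)-5-(hydroxymethyl)dihydrofuran-2(3H)-one
Product: 3 (R)-5-{[(triethylsilyl)oxy]methyl}dihydrofuran-2(3H)-one
Conditions: Et3SiCl, imidazole, CH2Cl2, 0 °C → rt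
Reagents that add atoms: chlorotriethylsilane, CC[Si](Cl)(CC)CC
Why: Standard silyl ether formation at a primary alcohol; the triethylsilyl ether is chosen because it can later be oxidised directly to the aldehyde.

Step 3
Reactants: 3 (R)-5-{[(triethylsilyl)oxy]methyl}dihydrofuran-2(3H)-one
Product: 6 (R)-5-{[(triethylsilyl)oxy]methyl}furan-2(5H)-one, via phenylselenide 4 (not isolated), via selenoxide 5 (not isolated)
Conditions: LiN(iPr)2 (LDA), THF, −78 °C; PhSeBr; then pyridine, 30% H2O2, 0 °C → rt
Reagents that add atoms: none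
Why: α-Selenenylation at C11 followed by oxidation and syn elimination (selenoxide elimination) should give the butenolide under conditions too mild to enolise the γ-stereocentre C8.

Step 4
Reactants: 6 (R)-5-{[(triethylsilyl)oxy]methyl}furan-2(5H)-one
Product: 7 (4R,5R)-4-(1,3-dioxolan-2-yl)-5-{[(triethylsilyl)oxy]methyl}dihydrofuran-2(3H)-one
Conditions: hν (medium-pressure Hg lamp, Pyrex), Ph2CO (10 mol%), degassed 1,3-dioxolane as solvent, 0–5 °C
Reagents that add atoms: 1,3-dioxolane, C1COCO1
Why: Benzophenone-sensitised radical conjugate addition: the 1,3-dioxolan-2-yl radical should add to C7 anti to the C8 side chain, which sets the trans C7/C8 relationship and brings in C6 at the aldehyde oxidation level.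

Step 5
Reactants: 7 (4R,5R)-4-(1,3-dioxolan-2-yl)-5-{[(triethylsilyl)oxy]methyl}dihydrofuran-2(3H)-one
Product: 8 (2R,3R)-3-(1,3-dioxolan-2-yl)-5-oxotetrahydrofuran-2-carbaldehyde
Conditions: (COCl)2, DMSO, CH2Cl2, −78 → −30 °C; Et3N, −78 °C → rt; used crude
Reagents that add atoms: none
Why: Swern oxidation applied directly to the primary triethylsilyl ether, which the chlorosulfonium reagent cleaves and oxidises in one operation; cold base and immediate use should keep C8 from epimerising.

Step 6
Reactants: 9 propyne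
Product: 11 2-[(Z)-2-bromoprop-1-en-1-yl]-4,4,5,5-tetramethyl-1,3,2-dioxaborolane, via dibromoborane 10 (not isolated)
Conditions: BBr3, CH2Cl2, −78 °C → rt; then pinacol, 0 °C → rt
Reagents that add atoms: boron tribromide, BrB(Br)Br; pinacol, CC(C)(O)C(C)(C)O
Why: syn-Bromoboration of the alkyne (haloboration) places Br and B cis with boron on the terminal carbon, and ester exchange with pinacol should fix this as the stable Z bromoalkenyl boronate.

Step 7
Reactants: 11 2-[(Z)-2-bromoprop-1-en-1-yl]-4,4,5,5-tetramethyl-1,3,2-dioxaborolane; 12 ethynyltrimethylsilane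
Product: 14 4,4,5,5-tetramethyl-2-[(1Z)-2-methyl-4-(trimethylsilyl)but-1-en-3-yn-1-yl]-1,3,2-dioxaborolane, via alkynylzinc chloride 13 (not isolated)
Conditions: 12, n-BuLi, THF, −78 °C; ZnCl2, → 0 °C; then 11, Pd(PPh3)4 (3 mol%), THF, rt
Reagents that add atoms: none
Why: Negishi coupling at the C–Br bond proceeds with retention of alkene geometry and, being base-free, should leave the pinacol boronate intact.

Step 8
Reactants: 14 4,4,5,5-tetramethyl-2-[(1Z)-2-methyl-4-(trimethylsilyl)but-1-en-3-yn-1-yl]-1,3,2-dioxaborolane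
Product: 15 4,4,5,5-tetramethyl-2-[(2Z)-3-methyl-5-(trimethylsilyl)pent-2-en-4-yn-1-yl]-1,3,2-dioxaborolane
Conditions: ICH2Cl, n-BuLi, THF, −78 °C → rt
Reagents that add atoms: chloroiodomethane, ClCI
Why: Matteson homologation: chloromethyllithium adds to boron and the alkenyl group migrates with retention, so the allylboronate should keep the alkynyl group cis to CH2B without passing through any allyl-metal species that could scramble geometry.

Step 9
Reactants: 8 (2R,3R)-3-(1,3-dioxolan-2-yl)-5-oxotetrahydrofuran-2-carbaldehyde; 15 4,4,5,5-tetramethyl-2-[(2Z)-3-methyl-5-(trimethylsilyl)pent-2-en-4-yn-1-yl]-1,3,2-dioxaborolane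
Product: 17 (4R,5R)-4-(1,3-dioxolan-2-yl)-5-[(1S,2S)-2-ethynyl-1-hydroxy-2-methylbut-3-en-1-yl]dihydrofuran-2(3H)-one, via O9-boryl ether 16 (not isolated)
Conditions: toluene, 4 Å MS, rt; then TBAF, AcOH, THF, 0 °C → rt
Reagents that add atoms: none
Why: Allylboration through a Zimmerman–Traxler chair, in which the Z-alkynyl group is axial and the E-methyl equatorial (C10 relative to C9) while Felkin–Anh attack anti to the C8–O bond, reinforced by the Z substituent of the boronate, sets C9 anti to O8; fluoride then cleaves the borate and the C-silyl group.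

Step 10
Reactants: 17 (4R,5R)-4-(1,3-dioxolan-2-yl)-5-[(1S,2S)-2-ethynyl-1-hydroxy-2-methylbut-3-en-1-yl]dihydrofuran-2(3H)-one
Product: 19 (4R,5R)-4-(1,3-dioxolan-2-yl)-5-[(1S,2S)-2-ethenyl-1-hydroxy-2-methylpenta-3,4-dien-1-yl]dihydrofuran-2(3H)-one, via propargylic amine 18 (not isolated)
Conditions: (CH2O)n, Cy2NH, CuI (copper iodide, 0.5 equiv), 1,4-dioxane, reflux
Reagents that add atoms: paraformaldehyde (as formaldehyde), C=O
Why: Crabbé homologation: copper-mediated Mannich coupling of the terminal alkyne and 1,5-hydride transfer with loss of the imine should give the terminal allene (C3 from formaldehyde) under conditions that tolerate a free hydroxyl, the lactone and the acetal.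

Step 11
Reactants: 19 (4R,5R)-4-(1,3-dioxolan-2-yl)-5-[(1S,2S)-2-ethenyl-1-hydroxy-2-methylpenta-3,4-dien-1-yl]dihydrofuran-2(3H)-one
Product: 22 (2R,3R)-2-{(1S,2S)-2-ethenyl-2-methyl-1-[(triethylsilyl)oxy]penta-3,4-dien-1-yl}-5-oxotetrahydrofuran-3-carbaldehyde, via O9-TES acetal 20 (not isolated), via collidinium triflate 21 (not isolated)
Conditions: Et3SiOTf (3.5 equiv), 2,4,6-collidine (5 equiv), CH2Cl2, −78 → 0 °C; then H2O, rt
Reagents that add atoms: triethylsilyl trifluoromethanesulfonate, CC[Si](CC)(CC)OS(=O)(=O)C(F)(F)F; water, O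
Why: The silyl triflate first silylates O9 and then, with collidine, opens the dioxolane to a collidinium salt that water hydrolyses to the aldehyde (silyl triflate/pyridine-base acetal cleavage), a non-acidic and only weakly basic unmasking that the allene, the silyl ether and the elimination-prone aldehyde should survive.

Step 12
Reactants: 22 (2R,3R)-2-{(1S,2S)-2-ethenyl-2-methyl-1-[(triethylsilyl)oxy]penta-3,4-dien-1-yl}-5-oxotetrahydrofuran-3-carbaldehyde
Product: 24 ring-A-closed lactone with 5β-[1-(pinacolboryl)vinyl] 6β-OH 9α-OSiEt3, via O6-boryl ether 23 (not isolated)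
Conditions: CuCl (10 mol%), Xantphos (11 mol%), NaOtBu (12 mol%), B2pin2 (1.2 equiv), THF, 0 °C → rt; then aq. NH4Cl
Reagents that add atoms: bis(pinacolato)diboron, CC1(C)OB(OC1(C)C)B1OC(C)(C)C(C)(C)O1
Why: A ligated monovalent copper boryl, formed from the copper alkoxide and B2pin2, adds syn across the terminal C3=C4 bond of the allene from the face remote from quaternary C10, giving the Z 2-boryl allylcopper (Cu on C3, B on C4) that attacks the C6 aldehyde through C5 in a closed six-membered transition state, after which exchange of the copper alkoxide with B2pin2 gives 23 and returns the catalyst without stoichiometric base. The closest known reaction type is the copper-catalysed borylative coupling of allenes with aldehydes and ketones, including intramolecular allene–ketone cyclisations. Ring A closes by 6-exo-trig attack of C5 on the C6 carbonyl. C5 and C6 are set together: the Z geometry puts C10 axial and C7 equatorial in the chair transition state, which can only fuse cis to the forming ring-A chair that the trans lactone locks (C7–C11 and C8–O equatorial, C9–OSiEt3 and C10–methyl axial), so the borylvinyl group should end equatorial (β) and O6 axial (β), whereas the other cis isomer would need the E allylcopper with C7 axial and would place the borylvinyl group syn-axial to the C9 silyloxy group. The step needs borylcupration of the allene in preference to the aldehyde and the C10 vinyl group, boron on the central carbon, and ring closure faster than E/Z equilibration of the allylcopper or β-elimination of the lactone carboxylate; the higher reactivity of allenes towards copper boryls, the phosphine ligand, the intramolecular trap and the near-absence of free alkoxide are expected to secure these.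

Step 13
Reactants: 24 ring-A-closed lactone with 5β-[1-(pinacolboryl)vinyl] 6β-OH 9α-OSiEt3
Product: 25 6-O-TBS ether of 24
Conditions: tBuMe2SiOTf, 2,6-lutidine, CH2Cl2, −78 → 0 °C
Reagents that add atoms: tert-butyldimethylsilyl trifluoromethanesulfonate, CC(C)(C)[Si](C)(C)OS(=O)(=O)C(F)(F)F
Why: Silyl triflate silylation of the hindered axial C6 alcohol (silyl ether formation), so that no alkoxide can bind the neighbouring boron in the next step.

Step 14
Reactants: 25 6-O-TBS ether of 24
Product: 27 C15 allylic alcohol, via allylboronate 26 (not isolated)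
Conditions: ICH2Cl (3 equiv), n-BuLi (2.5 equiv, added last), THF, −78 °C → rt; then NaBO3·4H2O, THF/H2O, rt
Reagents that add atoms: chloroiodomethane, ClCI; sodium perborate, [Na+].[O-]OB=O
Why: Matteson homologation (1,2-migration of the alkenyl group to the chloromethyl carbon on boron) followed by perborate oxidation of the allylboronate should give the C15 alcohol, the carbenoid being generated in the presence of the boronate at −78 °C so that it is captured at boron before it can reach the lactone.

Step 15
Reactants: 27 C15 allylic alcohol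
Product: 28 15-O-TBDPS ether of 27
Conditions: tBuPh2SiCl, imidazole, DMF, rt
Reagents that add atoms: tert-butylchlorodiphenylsilane, CC(C)(C)[Si](Cl)(c1ccccc1)c1ccccc1
Why: Silyl ether formation at the only free, primary allylic hydroxyl; this robust group should survive the later acid removal of the C9 triethylsilyl ether.

Step 16
Reactants: 28 15-O-TBDPS ether of 27
Product: 31 11(13)-methylene lactone, via Mannich base 29 (not isolated), via methiodide 30 (not isolated)
Conditions: LiN(iPr)2 (LDA), THF, −78 °C; CH2=NMe2+ I−, −78 °C → rt; then MeI, rt; then aq. NaHCO3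
Reagents that add atoms: Eschenmoser's salt (N,N-dimethylmethyleneiminium iodide), C=[N+](C)C.[I-]
Why: α-Methylenation of the lactone by enolisation at C11, Mannich reaction with Eschenmoser's salt, quaternisation and elimination of trimethylamine; only C11 carries acidic hydrogens, C7 bears no β-leaving group, and no stereocentre is affected.

Step 17
Reactants: 31 11(13)-methylene lactone
Product: 32 9α-alcohol
Conditions: CSA (cat.), MeOH/CH2Cl2, 0 °C
Reagents that add atoms: none
Why: Acid-catalysed methanolysis should remove the triethylsilyl ether much faster than the hindered secondary TBS ether and the primary TBDPS ether (selective silyl ether cleavage).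

Step 18
Reactants: 32 9α-alcohol; 33 angelic acid
Product: 35 9-O-angelate, via mixed anhydride 34 (not isolated)
Conditions: 33, 2,4,6-Cl3C6H2COCl, Et3N, toluene, rt; then 32, toluene, 80 °C
Reagents that add atoms: none
Why: Yamaguchi esterification: the mixed anhydride acylates the hindered axial C9 alcohol at the angeloyl carbonyl without a nucleophilic catalyst, conditions under which the Z geometry of the angelate should be kept.

Step 19
Reactants: 35 9-O-angelate
Product: 36 6,15-diol
Conditions: HF·pyridine, pyridine, THF, 0 °C → rt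
Reagents that add atoms: none
Why: Fluoride-mediated silyl ether cleavage should remove both remaining silyl groups under buffered acidic conditions that the angelate, the α-methylene lactone and the alkenes tolerate.

Step 20
Reactants: 36 6,15-diol
Product: 37 target CNP0320538.1
Conditions: MnO2 (activated, excess), CH2Cl2, rt
Reagents that add atoms: none
Why: Manganese dioxide oxidises the primary allylic C15 alcohol selectively (allylic oxidation) and should leave the non-allylic secondary C6 alcohol, completing the 2-substituted acrolein.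

Compound list
1 | (R)-5-oxotetrahydrofuran-2-carboxylic acid | OC(=O)[C@H]1CCC(=O)O1 | starting material
2 | (R)-5-(hydroxymethyl)dihydrofuran-2(3H)-one | OC[C@H]1CCC(=O)O1 | intermediate
3 | (R)-5-{[(triethylsilyl)oxy]methyl}dihydrofuran-2(3H)-one | CC[Si](CC)(CC)OC[C@H]1CCC(=O)O1 | intermediate
4 | (5R)-3-(phenylselanyl)-5-{[(triethylsilyl)oxy]methyl}dihydrofuran-2(3H)-one, C3 epimers, formed in the flask | CC[Si](CC)(CC)OC[C@H]1CC([Se]c2ccccc2)C(=O)O1 | intermediate
5 | selenoxide of 4, formed in the flask | CC[Si](CC)(CC)OC[C@H]1CC([Se](=O)c2ccccc2)C(=O)O1 | intermediate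
6 | (R)-5-{[(triethylsilyl)oxy]methyl}furan-2(5H)-one | CC[Si](CC)(CC)OC[C@H]1C=CC(=O)O1 | intermediate
7 | (4R,5R)-4-(1,3-dioxolan-2-yl)-5-{[(triethylsilyl)oxy]methyl}dihydrofuran-2(3H)-one (trans) | CC[Si](CC)(CC)OC[C@@H]1OC(=O)C[C@H]1C2OCCO2 | intermediate
8 | (2R,3R)-3-(1,3-dioxolan-2-yl)-5-oxotetrahydrofuran-2-carbaldehyde | O=C[C@@H]1OC(=O)C[C@H]1C2OCCO2 | intermediate
9 | propyne | CC#C | starting material
10 | (Z)-(2-bromoprop-1-en-1-yl)dibromoborane, formed in the flask | C/C(Br)=C/B(Br)Br | intermediate
11 | 2-[(Z)-2-bromoprop-1-en-1-yl]-4,4,5,5-tetramethyl-1,3,2-dioxaborolane | C/C(Br)=C/B1OC(C)(C)C(C)(C)O1 | intermediate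
12 | ethynyltrimethylsilane | C#C[Si](C)(C)C | starting material
13 | [(trimethylsilyl)ethynyl]zinc chloride, formed in the flask | C[Si](C)(C)C#C[Zn]Cl | intermediate
14 | 4,4,5,5-tetramethyl-2-[(1Z)-2-methyl-4-(trimethylsilyl)but-1-en-3-yn-1-yl]-1,3,2-dioxaborolane | C/C(C#C[Si](C)(C)C)=C/B1OC(C)(C)C(C)(C)O1 | intermediate
15 | 4,4,5,5-tetramethyl-2-[(2Z)-3-methyl-5-(trimethylsilyl)pent-2-en-4-yn-1-yl]-1,3,2-dioxaborolane | C[Si](C)(C)C#C/C(C)=C\CB1OC(C)(C)C(C)(C)O1 | intermediate
16 | O9-pinacolboryl ether of the C-trimethylsilyl alkyne corresponding to 17, formed in the flask | C=C[C@@](C)(C#C[Si](C)(C)C)[C@H](OB1OC(C)(C)C(C)(C)O1)[C@@H]2OC(=O)C[C@H]2C3OCCO3 | intermediate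
17 | (4R,5R)-4-(1,3-dioxolan-2-yl)-5-[(1S,2S)-2-ethynyl-1-hydroxy-2-methylbut-3-en-1-yl]dihydrofuran-2(3H)-one | C=C[C@@](C)(C#C)[C@H](O)[C@@H]1OC(=O)C[C@H]1C2OCCO2 | intermediate
18 | N,N-dicyclohexyl propargylic amine of 17 (alkyne terminus bearing CH2NCy2), formed in the flask | C=C[C@@](C)(C#CCN(C3CCCCC3)C4CCCCC4)[C@H](O)[C@@H]1OC(=O)C[C@H]1C2OCCO2 | intermediate
19 | (4R,5R)-4-(1,3-dioxolan-2-yl)-5-[(1S,2S)-2-ethenyl-1-hydroxy-2-methylpenta-3,4-dien-1-yl]dihydrofuran-2(3H)-one | C=C[C@@](C)(C=C=C)[C@H](O)[C@@H]1OC(=O)C[C@H]1C2OCCO2 | intermediate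
20 | 9-O-triethylsilyl ether of 19, formed in the flask | C=C[C@@](C)(C=C=C)[C@H](O[Si](CC)(CC)CC)[C@@H]1OC(=O)C[C@H]1C2OCCO2 | intermediate
21 | 2,4,6-trimethylpyridinium adduct at C6 of 20 (C6 bearing the collidinium nitrogen and a 2-(triethylsilyloxy)ethoxy group), triflate salt, formed in the flask | C=C[C@@](C)(C=C=C)[C@H](O[Si](CC)(CC)CC)[C@@H]1OC(=O)C[C@H]1C(OCCO[Si](CC)(CC)CC)[n+]2c(C)cc(C)cc2C.[O-]S(=O)(=O)C(F)(F)F | intermediate
22 | (2R,3R)-2-{(1S,2S)-2-ethenyl-2-methyl-1-[(triethylsilyl)oxy]penta-3,4-dien-1-yl}-5-oxotetrahydrofuran-3-carbaldehyde (key-step precursor) | C=C[C@@](C)(C=C=C)[C@H](O[Si](CC)(CC)CC)[C@@H]1OC(=O)C[C@H]1C=O | intermediate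
23 | O6-pinacolboryl ether of 24, formed in the flask | C=C[C@]1(C)[C@H](O[Si](CC)(CC)CC)[C@@H]2OC(=O)C[C@H]2[C@@H](OB3OC(C)(C)C(C)(C)O3)[C@H]1C(=C)B4OC(C)(C)C(C)(C)O4 | intermediate
24 | key-step product: trans-fused 8α,12-lactone on ring A with 5β-[1-(pinacolboryl)vinyl], 6β-OH, 9α-OSiEt3, 10β-methyl and 10α-vinyl (5S,6S,7S,8R,9S,10S) | C=C[C@]1(C)[C@H](O[Si](CC)(CC)CC)[C@@H]2OC(=O)C[C@H]2[C@@H](O)[C@H]1C(=C)B3OC(C)(C)C(C)(C)O3 | intermediate
25 | 6-O-tert-butyldimethylsilyl ether of 24 | C=C[C@]1(C)[C@H](O[Si](CC)(CC)CC)[C@@H]2OC(=O)C[C@H]2[C@@H](O[Si](C)(C)C(C)(C)C)[C@H]1C(=C)B3OC(C)(C)C(C)(C)O3 | intermediate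
26 | allylboronate: as 25 but with C4 carrying CH2–B(pin) (C15 inserted), formed in the flask | C=C[C@]1(C)[C@H](O[Si](CC)(CC)CC)[C@@H]2OC(=O)C[C@H]2[C@@H](O[Si](C)(C)C(C)(C)C)[C@H]1C(=C)CB3OC(C)(C)C(C)(C)O3 | intermediate
27 | C15 allylic alcohol: as 25 but with C5 carrying C(=CH2)CH2OH | C=C[C@]1(C)[C@H](O[Si](CC)(CC)CC)[C@@H]2OC(=O)C[C@H]2[C@@H](O[Si](C)(C)C(C)(C)C)[C@H]1C(=C)CO | intermediate
28 | 15-O-tert-butyldiphenylsilyl ether of 27 | C=C[C@]1(C)[C@H](O[Si](CC)(CC)CC)[C@@H]2OC(=O)C[C@H]2[C@@H](O[Si](C)(C)C(C)(C)C)[C@H]1C(=C)CO[Si](c3ccccc3)(c4ccccc4)C(C)(C)C | intermediate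
29 | 11-(dimethylaminomethyl) lactone from 28 (C11 epimers), formed in the flask | C=C[C@]1(C)[C@H](O[Si](CC)(CC)CC)[C@@H]2OC(=O)C(CN(C)C)[C@H]2[C@@H](O[Si](C)(C)C(C)(C)C)[C@H]1C(=C)CO[Si](c3ccccc3)(c4ccccc4)C(C)(C)C | intermediate
30 | trimethylammonium iodide of 29, formed in the flask | C=C[C@]1(C)[C@H](O[Si](CC)(CC)CC)[C@@H]2OC(=O)C(C[N+](C)(C)C)[C@H]2[C@@H](O[Si](C)(C)C(C)(C)C)[C@H]1C(=C)CO[Si](c3ccccc3)(c4ccccc4)C(C)(C)C.[I-] | intermediate
31 | 11(13)-methylene lactone with 6-OTBS, 9-OSiEt3, 15-OTBDPS | C=C[C@]1(C)[C@H](O[Si](CC)(CC)CC)[C@@H]2OC(=O)C(=C)[C@H]2[C@@H](O[Si](C)(C)C(C)(C)C)[C@H]1C(=C)CO[Si](c3ccccc3)(c4ccccc4)C(C)(C)C | intermediate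
32 | 9α-alcohol from 31 | C=C[C@]1(C)[C@H](O)[C@@H]2OC(=O)C(=C)[C@H]2[C@@H](O[Si](C)(C)C(C)(C)C)[C@H]1C(=C)CO[Si](c3ccccc3)(c4ccccc4)C(C)(C)C | intermediate
33 | angelic acid, (2Z)-2-methylbut-2-enoic acid | C/C=C(/C)C(=O)O | starting material
34 | angelic 2,4,6-trichlorobenzoic anhydride, formed in the flask | C/C=C(/C)C(=O)OC(=O)c1c(Cl)cc(Cl)cc1Cl | intermediate
35 | 9-O-angelate of 32 | C=C[C@]1(C)[C@H](OC(=O)/C(C)=C\C)[C@@H]2OC(=O)C(=C)[C@H]2[C@@H](O[Si](C)(C)C(C)(C)C)[C@H]1C(=C)CO[Si](c3ccccc3)(c4ccccc4)C(C)(C)C | intermediate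
36 | 6β,15-diol 9-O-angelate | C=C[C@]1(C)[C@H](OC(=O)/C(C)=C\C)[C@@H]2OC(=O)C(=C)[C@H]2[C@@H](O)[C@H]1C(=C)CO | intermediate
37 | CNP0320538.1 (5R,6S,7S,8R,9S,10S) | C=C[C@]1(C)[C@H](OC(=O)/C(C)=C\C)[C@@H]2OC(=O)C(=C)[C@H]2[C@@H](O)[C@H]1C(=C)C=O | target

Total step count: 20. Longest linear sequence: 17 (steps 1–5 and 9–20).

Steps most likely to fail

Step 12. Borylcupration of the aldehyde or protonation of the allylcopper may outrun ring closure. The allylcopper may equilibrate to its E isomer and close trans. The alkoxide may open the lactone by β-elimination. The fallback sets out from 22 and uses a known palladium-catalysed bismetallative allene–aldehyde cyclisation, which closes the same C5–C6 bond through an allylstannane and is known to give cis-2-alkenylcycloalkanols. Treatment of 22 with Bu3Sn–SnBu3 and [PdCl(C3H5)]2 (cat.) in THF at rt should give the O-stannyl ether F1, which is hydrolysed on work-up to the vinylstannane alcohol F2. Iododestannylation (I2, CH2Cl2, 0 °C) should then give the vinyl iodide F3. Miyaura borylation of F3 (B2pin2, PdCl2(PPh3)2, PPh3, KOPh, toluene, 50 °C) comes back to the route at 24.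

Step 9. Slow addition of the hindered pinacol boronate may let the α-acyloxy aldehyde hydrate, epimerise or decompose, and the Felkin preference at rt may be too small. The fallback sets out from 15 and changes the allylating species. Activation of 15 with n-BuLi and then trifluoroacetic anhydride (THF, −78 °C) should give the much more reactive B-butyl borinic ester F4. F4 should add to 8 at −78 °C through the same chair transition state and give the O-borinate F5. The fluoride work-up of step 9 then comes back to the route at 17.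

Step 14. The carbenoid or butyllithium may attack the lactone carbonyl, or ate-complex formation at the hindered boron may be too slow. The fallback sets out from 25 and avoids organolithium reagents. Iododeboronation (NaOH, I2, THF, 0 °C, with a mildly acidic work-up so that any opened lactone recloses) should give the vinyl iodide F6. Stille coupling of F6 with (tributylstannyl)methanol (Pd(PPh3)4, toluene, 90 °C) comes back to the route at 27.

Further compounds
F1 | step 12 | O6-tributylstannyl ether of F2, formed in the flask | C=C[C@]1(C)[C@H](O[Si](CC)(CC)CC)[C@@H]2OC(=O)C[C@H]2[C@@H](O[Sn](CCCC)(CCCC)CCCC)[C@H]1C(=C)[Sn](CCCC)(CCCC)CCCC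
F2 | step 12 | vinylstannane alcohol: as 24 but with SnBu3 in place of B(pin) | C=C[C@]1(C)[C@H](O[Si](CC)(CC)CC)[C@@H]2OC(=O)C[C@H]2[C@@H](O)[C@H]1C(=C)[Sn](CCCC)(CCCC)CCCC
F3 | step 12 | vinyl iodide alcohol: as 24 but with I in place of B(pin) | C=C[C@]1(C)[C@H](O[Si](CC)(CC)CC)[C@@H]2OC(=O)C[C@H]2[C@@H](O)[C@H]1C(=C)I
F4 | step 9 | B-butyl borinic ester of the (2Z)-3-methyl-5-(trimethylsilyl)pent-2-en-4-yn-1-yl group with a mono(trifluoroacetyl)pinacol ligand, formed in the flask | C[Si](C)(C)C#C/C(C)=C\CB(CCCC)OC(C)(C)C(C)(C)OC(=O)C(F)(F)F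
F5 | step 9 | O9-borinate of the C-trimethylsilyl alkyne corresponding to 17, formed in the flask | C=C[C@@](C)(C#C[Si](C)(C)C)[C@H](OB(CCCC)OC(C)(C)C(C)(C)OC(=O)C(F)(F)F)[C@@H]1OC(=O)C[C@H]1C2OCCO2
F6 | step 14 | vinyl iodide: as 25 but with I in place of B(pin) | C=C[C@]1(C)[C@H](O[Si](CC)(CC)CC)[C@@H]2OC(=O)C[C@H]2[C@@H](O[Si](C)(C)C(C)(C)C)[C@H]1C(=C)I
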